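Every carbon of ring A can be drawn from an alkyne, because its diaryl ether oxygen (on C1) and its ester carbonyl carbon (on C2) sit on adjacent carbons, with the 2-oxoheptyl arm on C3, the methoxy group on C5, and C4 and C6 as CH. The three alkynes are an ynoate acylating one ring B catechol oxygen, an ethynyl ether on the other, and methoxyacetylene. A rhodium-catalysed (2+2+2) cycloaddition then makes the C1–C2, C3–C4 and C5–C6 bonds and completes ring A and the seven-membered lactone ring in one operation. The precursor is this diyne carried on the finished spirolactone (phenol as MOM ether, ketone as dioxolane).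

Key step: step 17

Remark: ring A is the methoxy-bearing arene and ring B the arene fused to the spirolactone. The target is (S) at the spiro carbon and (R) at the methyl-bearing carbon. The (S) spiro epimer is the anomerically favoured one (lactone oxygen axial on the oxane chair, methyl equatorial), so it is set and kept under thermodynamic control.
Remark: the two catechol oxygens are told apart by an alkyl-type, fluoride-labile acetal that cannot migrate between neighbouring oxygens. Acid 24 and alkyne 29 are prepared before they are needed. 2-Bromo-4-methoxy-6-methylbenzoic acid, used only in one fallback, is assumed to be purchasable.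

Step 1
Reactants: 1 (R)-propylene oxide; 2 ethyl propiolate
Product: 4 ethyl (5R)-5-hydroxyhex-2-ynoate, via ethyl 3-lithiopropiolate 3 (not isolated)
Conditions: 2, n-BuLi, THF, −78 °C; BF3·OEt2; 1, −78 °C; H2O
Reagents that add atoms: none
Why: The lithium acetylide opens the BF3-activated epoxide at its CH2 carbon (Yamaguchi–Hirao alkynylation), so the (R) carbinol centre is carried over untouched.

Step 2
Reactants: 4 ethyl (5R)-5-hydroxyhex-2-ynoate
Product: 6 (6R)-6-methyloxan-2-one, via ethyl (5R)-5-hydroxyhexanoate 5 (not isolated)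
Conditions: H2 (1 atm), Pd/C, EtOAc, rt; filter; TsOH·H2O (cat.), CH2Cl2, rt
Reagents that add atoms: none
Why: Catalytic hydrogenation saturates the alkyne and the δ-hydroxy ester lactonises under acid catalysis without touching the stereocentre.

Step 3
Reactants: 7 methyl orsellinate
Product: 8 methyl 2-hydroxy-6-methyl-4-{[tri(propan-2-yl)silyl]oxymethoxy}benzoate
Conditions: i-Pr3SiOCH2Cl, i-Pr2NEt, CH2Cl2, 0 °C → rt
Reagents that add atoms: (triisopropylsiloxy)methyl chloride, CC(C)[Si](OCCl)(C(C)C)C(C)C
Why: Williamson-type O-alkylation with the α-chloro ether should occur only at the 4-OH, because the 2-OH is hydrogen-bonded to the ester.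

Step 4
Reactants: 8 methyl 2-hydroxy-6-methyl-4-{[tri(propan-2-yl)silyl]oxymethoxy}benzoate
Product: 9 methyl 2-(methoxymethoxy)-6-methyl-4-{[tri(propan-2-yl)silyl]oxymethoxy}benzoate
Conditions: NaH, DMF, 0 °C; MOMCl, 0 °C → rt
Reagents that add atoms: chloromethyl methyl ether, COCCl
Why: The sodium salt of the chelated phenol is alkylated by the α-chloro ether (Williamson ether synthesis), giving a fully protected toluate fit for benzylic lithiation.

Step 5
Reactants: 9 methyl 2-(methoxymethoxy)-6-methyl-4-{[tri(propan-2-yl)silyl]oxymethoxy}benzoate; 6 (6R)-6-methyloxan-2-one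
Product: 11 methyl 2-[(6R)-6-hydroxy-2-oxoheptyl]-6-(methoxymethoxy)-4-{[tri(propan-2-yl)silyl]oxymethoxy}benzoate, via benzylic lithium species 10 (not isolated)
Conditions: LiN(i-Pr)2, THF, −78 °C; 6, −78 °C; AcOH, −78 °C → rt
Reagents that add atoms: none
Why: Lateral lithiation of the ortho-toluate gives a benzylic anion that adds once to the lactone carbonyl (the lithium lactol alkoxide holds at −78 °C), and the hydroxy ketone, in equilibrium with its lactol, is released on quench with the carbinol centre unchanged.

Step 6
Reactants: 11 methyl 2-[(6R)-6-hydroxy-2-oxoheptyl]-6-(methoxymethoxy)-4-{[tri(propan-2-yl)silyl]oxymethoxy}benzoate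
Product: 12 (3S,6'R)-8-(methoxymethoxy)-6'-methyl-6-{[tri(propan-2-yl)silyl]oxymethoxy}spiro[isochromane-3,2'-oxan]-1-one
Conditions: CSA (0.2 equiv), CH2Cl2, rt
Reagents that add atoms: none
Why: Acid-catalysed spiroketalisation and lactonisation (lactol oxygen onto the ester, loss of methanol) run reversibly through the oxocarbenium ion, so the spiro carbon should settle as the anomerically stabilised (S) epimer with the lactone oxygen axial on the oxane chair and the methyl group equatorial.

Step 7
Reactants: 12 (3S,6'R)-8-(methoxymethoxy)-6'-methyl-6-{[tri(propan-2-yl)silyl]oxymethoxy}spiro[isochromane-3,2'-oxan]-1-one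
Product: 13 (3S,6'R)-5-bromo-8-(methoxymethoxy)-6'-methyl-6-{[tri(propan-2-yl)silyl]oxymethoxy}spiro[isochromane-3,2'-oxan]-1-one
Conditions: NBS, MeCN, 0 °C, dark
Reagents that add atoms: N-bromosuccinimide, O=C1CCC(=O)N1Br
Why: Electrophilic aromatic bromination should go to C5 of ring B, which is para to the MOM ether and ortho to the other acetal oxygen, whereas C7 is shielded between two alkoxy groups.

Step 8
Reactants: 13 (3S,6'R)-5-bromo-8-(methoxymethoxy)-6'-methyl-6-{[tri(propan-2-yl)silyl]oxymethoxy}spiro[isochromane-3,2'-oxan]-1-one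
Product: 15 (3S,6'R)-5-hydroxy-8-(methoxymethoxy)-6'-methyl-6-{[tri(propan-2-yl)silyl]oxymethoxy}spiro[isochromane-3,2'-oxan]-1-one, via pinacol boronate 14 (not isolated)
Conditions: B2pin2, Pd(OAc)2, SPhos, KOAc, 1,4-dioxane, 90 °C; then H2O2 (30% aq), NaHCO3, THF, 0 °C
Reagents that add atoms: hydrogen peroxide, OO
Why: Miyaura borylation of the aryl bromide followed by peroxide oxidation of the C–B bond (aryl shift from boron to oxygen) places the hydroxyl group exactly where the bromine was, under conditions mild enough for the acyl ketal.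

Step 9
Reactants: 15 (3S,6'R)-5-hydroxy-8-(methoxymethoxy)-6'-methyl-6-{[tri(propan-2-yl)silyl]oxymethoxy}spiro[isochromane-3,2'-oxan]-1-one; 16 (bromoethynyl)tri(propan-2-yl)silane
Product: 17 (3S,6'R)-8-(methoxymethoxy)-6'-methyl-5-({[tri(propan-2-yl)silyl]ethynyl}oxy)-6-{[tri(propan-2-yl)silyl]oxymethoxy}spiro[isochromane-3,2'-oxan]-1-one
Conditions: CuI, 1,10-phenanthroline, K3PO4, toluene, 90 °C
Reagents that add atoms: none
Why: Copper-catalysed Ullmann-type C(sp)–O coupling of the copper phenoxide with the bromoalkyne should give the silyl-capped aryl ynol ether, and since only one phenol is free the site is unambiguous.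

Step 10
Reactants: 17 (3S,6'R)-8-(methoxymethoxy)-6'-methyl-5-({[tri(propan-2-yl)silyl]ethynyl}oxy)-6-{[tri(propan-2-yl)silyl]oxymethoxy}spiro[isochromane-3,2'-oxan]-1-one
Product: 18 (3S,6'R)-5-(ethynyloxy)-6-hydroxy-8-(methoxymethoxy)-6'-methylspiro[isochromane-3,2'-oxan]-1-one
Conditions: n-Bu4NF, THF, 0 °C → rt; pH 7 buffer; used at once
Reagents that add atoms: none
Why: Fluoride removes the alkynyl silyl group and attacks the silicon of the silyloxymethyl acetal, whose hemiacetal anion loses formaldehyde, so one desilylation frees the terminal ynol ether and the neighbouring phenol while the MOM ether stays.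

Step 11
Reactants: 19 methyl 3-oxooctanoate
Product: 20 methyl 2-(2-pentyl-1,3-dioxolan-2-yl)acetate
Conditions: HOCH2CH2OH, TsOH·H2O (cat.), toluene, reflux (Dean–Stark)
Reagents that add atoms: ethylene glycol, OCCO
Why: Acid-catalysed ketalisation with azeotropic removal of water masks the ketone, which would otherwise lie β,γ to the later alkyne and isomerise.

Step 12
Reactants: 20 methyl 2-(2-pentyl-1,3-dioxolan-2-yl)acetate
Product: 21 2-(2-pentyl-1,3-dioxolan-2-yl)acetaldehyde
Conditions: i-Bu2AlH, CH2Cl2, −78 °C; potassium sodium tartrate (aq)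
Reagents that add atoms: none
Why: Partial reduction of the ester stops at the aldehyde because the aluminium hemiacetal, chelated by a ketal oxygen, persists at −78 °C until work-up.

Step 13
Reactants: 21 2-(2-pentyl-1,3-dioxolan-2-yl)acetaldehyde
Product: 22 2-pentyl-2-(prop-2-yn-1-yl)-1,3-dioxolane
Conditions: dimethyl (1-diazo-2-oxopropyl)phosphonate, K2CO3, MeOH, 0 °C → rt
Reagents that add atoms: dimethyl (1-diazo-2-oxopropyl)phosphonate, CC(=O)C(=[N+]=[N-])P(=O)(OC)OC
Why: Ohira–Bestmann homologation (Seyferth–Gilbert type) converts the aldehyde into the terminal alkyne under mild base that leaves the ketal alone.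

Step 14
Reactants: 22 2-pentyl-2-(prop-2-yn-1-yl)-1,3-dioxolane
Product: 24 4-(2-pentyl-1,3-dioxolan-2-yl)but-2-ynoic acid, via lithium acetylide 23 (not isolated)
Conditions: n-BuLi, THF, −78 °C; CO2; HCl (1 M, aq) to pH 4, 0 °C
Reagents that add atoms: carbon dioxide, O=C=O
Why: Deprotonation of the terminal alkyne and carboxylation of the acetylide give the ynoic acid, and the brief cold acidification spares the dioxolane.

Step 15
Reactants: 18 (3S,6'R)-5-(ethynyloxy)-6-hydroxy-8-(methoxymethoxy)-6'-methylspiro[isochromane-3,2'-oxan]-1-one; 24 4-(2-pentyl-1,3-dioxolan-2-yl)but-2-ynoic acid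
Product: 26 (3S,6'R)-5-(ethynyloxy)-8-(methoxymethoxy)-6'-methyl-1-oxospiro[isochromane-3,2'-oxan]-6-yl 4-(2-pentyl-1,3-dioxolan-2-yl)but-2-ynoate, via O-acylisourea 25 (not isolated)
Conditions: 24, DIC, CH2Cl2, 0 °C, 10 min; then 18, DMAP (cat.), 0 °C
Reagents that add atoms: none
Why: Steglich esterification with the acid activated before the phenol is added, so that no free carboxylic acid can add across the ynol ether, should acylate the only free phenol.

Step 16
Reactants: 27 chloroacetaldehyde dimethyl acetal
Product: 29 methoxyacetylene, via sodium methoxyacetylide 28 (not isolated)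
Conditions: NaNH2 (3 equiv), NH3 (l), −33 °C; NaCl (sat. aq), −70 °C → rt; distilled into cold CH2Cl2
Reagents that add atoms: none
Why: Two base-induced eliminations (methanol, then hydrogen chloride) give the alkoxyacetylene, which is held as its sodium acetylide until aqueous quench releases the volatile alkyne.

Step 17
Reactants: 26 catechol-tethered diyne; 29 methoxyacetylene
Product: 30 doubly protected target (depsidone with the ketone as dioxolane and the ring B phenol as MOM ether)
Conditions: [Rh(cod)2]BF4 (10 mol%), H8-BINAP (10 mol%), pre-hydrogenated, CH2Cl2, sealed tube, rt; 29 (5 equiv); 26 added slowly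
Reagents that add atoms: none
Why: Proposed new method: cationic monovalent rhodium with the bisphosphine should bind the two tethered alkynes and couple them oxidatively to a rhodacyclopentadiene in which the ynoate α-carbon is joined to the oxygen-bearing ynol ether carbon (C2–C1), after which insertion of methoxyacetylene into a Rh–C bond and reductive elimination form C3–C4 and C5–C6 and give the benzene ring. The nearest precedent is the rhodium-catalysed cyclotrimerisation of diynes linked through an ester with a third alkyne, which gives phthalide-type benzo-fused lactones; aryl ethynyl ethers are also known partners in rhodium cyclotrimerisations, but no example joins an ynol ether through a tether that ends in a seven-membered ring. The seven-membered lactone ring closes in the oxidative coupling step as an annulation across the O–aryl–aryl–O–C(=O) tether, and ring A closes in the final reductive elimination as a three-alkyne benzannulation. No stereocentre is formed, and the two existing ones lie far from the reacting carbons. Intramolecular pairing of the two alkynes in preference to dimerisation should follow from ring B, which fixes them on neighbouring oxygens at a five-atom distance with matched polarity (acceptor ynoate, donor ynol ether), helped by slow addition of 26 to excess 29. The regiochemistry needed, methoxy-bearing carbon bonded to the CH terminus of the ynol ether (C6), is favoured sterically because the other rhodacycle terminus (C3) carries the ketal arm and electronically because the nucleophilic CH of methoxyacetylene matches the electron-poor β-carbon of the ynoate.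

Step 18
Reactants: 30 doubly protected target
Product: 31 target CNP0301127.1
Conditions: HCl (2 M, aq), THF, rt → 40 °C
Reagents that add atoms: water, O
Why: Acid hydrolysis cleaves the MOM acetal and the dioxolane together, and because the spiro acyl ketal already has its thermodynamic (S) configuration any reversible opening under acid should return the same epimer.

Compound list
1 | (R)-propylene oxide, (2R)-2-methyloxirane | C[C@@H]1CO1 | starting material
2 | ethyl propiolate | C#CC(=O)OCC | starting material
3 | ethyl 3-lithiopropiolate | [Li]C#CC(=O)OCC | intermediate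
4 | ethyl (5R)-5-hydroxyhex-2-ynoate | C[C@@H](O)CC#CC(=O)OCC | intermediate
5 | ethyl (5R)-5-hydroxyhexanoate | C[C@@H](O)CCCC(=O)OCC | intermediate
6 | (6R)-6-methyloxan-2-one | C[C@@H]1CCCC(=O)O1 | intermediate
7 | methyl orsellinate, methyl 2,4-dihydroxy-6-methylbenzoate | COC(=O)c1c(C)cc(O)cc1O | starting material
8 | methyl 2-hydroxy-6-methyl-4-{[tri(propan-2-yl)silyl]oxymethoxy}benzoate | COC(=O)c1c(C)cc(OCO[Si](C(C)C)(C(C)C)C(C)C)cc1O | intermediate
9 | methyl 2-(methoxymethoxy)-6-methyl-4-{[tri(propan-2-yl)silyl]oxymethoxy}benzoate | COC(=O)c1c(C)cc(OCO[Si](C(C)C)(C(C)C)C(C)C)cc1OCOC | intermediate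
10 | benzylic lithium species of 9 (lithium on the former 6-methyl carbon) | [Li]Cc1cc(OCO[Si](C(C)C)(C(C)C)C(C)C)cc(OCOC)c1C(=O)OC | intermediate
11 | methyl 2-[(6R)-6-hydroxy-2-oxoheptyl]-6-(methoxymethoxy)-4-{[tri(propan-2-yl)silyl]oxymethoxy}benzoate | COC(=O)c1c(CC(=O)CCC[C@@H](C)O)cc(OCO[Si](C(C)C)(C(C)C)C(C)C)cc1OCOC | intermediate
12 | (3S,6'R)-8-(methoxymethoxy)-6'-methyl-6-{[tri(propan-2-yl)silyl]oxymethoxy}spiro[isochromane-3,2'-oxan]-1-one | CC(C)[Si](OCOc1cc(OCOC)c2c(c1)C[C@]1(CCC[C@@H](C)O1)OC2=O)(C(C)C)C(C)C | intermediate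
13 | 5-bromo derivative of 12 | CC(C)[Si](OCOc1cc(OCOC)c2c(c1Br)C[C@]1(CCC[C@@H](C)O1)OC2=O)(C(C)C)C(C)C | intermediate
14 | 5-(4,4,5,5-tetramethyl-1,3,2-dioxaborolan-2-yl) derivative of 12 | CC(C)[Si](OCOc1cc(OCOC)c2c(c1B3OC(C)(C)C(C)(C)O3)C[C@]1(CCC[C@@H](C)O1)OC2=O)(C(C)C)C(C)C | intermediate
15 | 5-hydroxy derivative of 12 | CC(C)[Si](OCOc1cc(OCOC)c2c(c1O)C[C@]1(CCC[C@@H](C)O1)OC2=O)(C(C)C)C(C)C | intermediate
16 | (bromoethynyl)tri(propan-2-yl)silane | CC(C)[Si](C#CBr)(C(C)C)C(C)C | starting material
17 | 5-({[tri(propan-2-yl)silyl]ethynyl}oxy) derivative of 12 | CC(C)[Si](OCOc1cc(OCOC)c2c(c1OC#C[Si](C(C)C)(C(C)C)C(C)C)C[C@]1(CCC[C@@H](C)O1)OC2=O)(C(C)C)C(C)C | intermediate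
18 | (3S,6'R)-5-(ethynyloxy)-6-hydroxy-8-(methoxymethoxy)-6'-methylspiro[isochromane-3,2'-oxan]-1-one | C#COc1c(O)cc(OCOC)c2c1C[C@]1(CCC[C@@H](C)O1)OC2=O | intermediate
19 | methyl 3-oxooctanoate | CCCCCC(=O)CC(=O)OC | starting material
20 | methyl 2-(2-pentyl-1,3-dioxolan-2-yl)acetate | CCCCCC1(OCCO1)CC(=O)OC | intermediate
21 | 2-(2-pentyl-1,3-dioxolan-2-yl)acetaldehyde | CCCCCC1(OCCO1)CC=O | intermediate
22 | 2-pentyl-2-(prop-2-yn-1-yl)-1,3-dioxolane | CCCCCC1(OCCO1)CC#C | intermediate
23 | lithium acetylide of 22 | CCCCCC1(OCCO1)CC#C[Li] | intermediate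
24 | 4-(2-pentyl-1,3-dioxolan-2-yl)but-2-ynoic acid | CCCCCC1(OCCO1)CC#CC(=O)O | intermediate
25 | O-acylisourea from 24 and N,N'-diisopropylcarbodiimide | CCCCCC1(OCCO1)CC#CC(=O)OC(=NC(C)C)NC(C)C | intermediate
26 | (3S,6'R)-5-(ethynyloxy)-8-(methoxymethoxy)-6'-methyl-1-oxospiro[isochromane-3,2'-oxan]-6-yl 4-(2-pentyl-1,3-dioxolan-2-yl)but-2-ynoate (catechol-tethered diyne) | CCCCCC1(OCCO1)CC#CC(=O)Oc1cc(OCOC)c2c(c1OC#C)C[C@]1(CCC[C@@H](C)O1)OC2=O | intermediate
27 | chloroacetaldehyde dimethyl acetal, 2-chloro-1,1-dimethoxyethane | COC(CCl)OC | starting material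
28 | sodium methoxyacetylide | [Na]C#COC | intermediate
29 | methoxyacetylene | COC#C | intermediate
30 | doubly protected target: depsidone in which ring A carries OMe and the (2-pentyl-1,3-dioxolan-2-yl)methyl arm and ring B carries the MOM ether and the fused (S)-spiro, (R)-methyl spirolactone | CCCCCC1(OCCO1)Cc1cc(OC)cc2c1C(=O)Oc1cc(OCOC)c3c(c1O2)C[C@]1(CCC[C@@H](C)O1)OC3=O | intermediate
31 | CNP0301127.1: depsidone with ring A OMe and 2-oxoheptyl arm, ring B free phenol, (S) spiro carbon and (R) methyl carbon | CCCCCC(=O)Cc1cc(OC)cc2c1C(=O)Oc1cc(O)c3c(c1O2)C[C@]1(CCC[C@@H](C)O1)OC3=O | target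

Total step count: 18.
Longest linear sequence: 11 steps (steps 3 to 10, then 15, 17 and 18, from methyl orsellinate 7).

Steps most likely to fail

Step 17. The two tethered alkynes may not couple across the seven-membered tether. The ynol ether may then oligomerise, methoxyacetylene may trimerise on its own, or methoxyacetylene may insert the wrong way round. The fallback uses known chemistry, sets out from phenol 15 and returns at 30, and brings ring A in preformed. Purchased 2-bromo-4-methoxy-6-methylbenzoic acid would be esterified with 2-(trimethylsilyl)ethanol (DIC, DMAP) to the silylethyl ester F1. Lateral lithiation (LiN(i-Pr)2, THF, −78 °C) and acylation with N-methoxy-N-methylhexanamide would give the benzyl ketone F2, and ketalisation (ethylene glycol, TsOH) the ketal bromide F3. Ullmann diaryl ether coupling of 15 with F3 (CuI, picolinic acid, K3PO4, DMSO, 90 °C) should give the diaryl ether F4. n-Bu4NF would then remove the silyloxymethyl acetal and the silylethyl ester together to give the hydroxy acid F5. Yamaguchi lactonisation (2,4,6-trichlorobenzoyl chloride, Et3N, then DMAP) would close the seven-membered lactone to 30.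

Step 9. The hindered phenoxide may fail to enter the copper cycle, so that the bromoalkyne homocouples or the phenoxide adds across it instead of substituting at the sp carbon. The fallback sets out from 15 and returns at 18. Copper-catalysed coupling of 15 with 1,1-dibromoethene (CuI, 2,2'-bipyridine, K3PO4, toluene, 100 °C, sealed) would give the 1-bromovinyl ether F6. Elimination of hydrogen bromide with KOt-Bu (THF, −40 °C → 0 °C) would give the ethynyl ether F7, still carrying the silyloxymethyl group, and n-Bu4NF would then give 18.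

Step 10. Once freed, the phenol may add to the neighbouring ethynyl ether during work-up and concentration (closure to a benzodioxole ketene acetal), so that 18 is lost before it can be acylated. The fallback sets out from 17 and returns at 26 without isolating 18. The desilylation would be run with n-Bu4NF at 0 °C and the resulting ammonium phenoxide acylated in the same flask with the symmetric anhydride F8, preformed from 24 and DIC (0.5 equiv).

Further compounds
F1 | step 17 | 2-(trimethylsilyl)ethyl 2-bromo-4-methoxy-6-methylbenzoate | C[Si](C)(C)CCOC(=O)c1c(C)cc(OC)cc1Br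
F2 | step 17 | 2-(trimethylsilyl)ethyl 2-bromo-4-methoxy-6-(2-oxoheptyl)benzoate | CCCCCC(=O)Cc1cc(OC)cc(Br)c1C(=O)OCC[Si](C)(C)C
F3 | step 17 | 2-(trimethylsilyl)ethyl 2-bromo-4-methoxy-6-[(2-pentyl-1,3-dioxolan-2-yl)methyl]benzoate | CCCCCC1(OCCO1)Cc1cc(OC)cc(Br)c1C(=O)OCC[Si](C)(C)C
F4 | step 17 | diaryl ether of 15 (through its 5-oxygen) with the ring A silylethyl ester | CCCCCC1(OCCO1)Cc1cc(OC)cc(Oc2c(OCO[Si](C(C)C)(C(C)C)C(C)C)cc(OCOC)c3c2C[C@]2(CCC[C@@H](C)O2)OC3=O)c1C(=O)OCC[Si](C)(C)C
F5 | step 17 | hydroxy acid (seco acid of 30) | CCCCCC1(OCCO1)Cc1cc(OC)cc(Oc2c(O)cc(OCOC)c3c2C[C@]2(CCC[C@@H](C)O2)OC3=O)c1C(=O)O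
F6 | step 9 | 5-(1-bromovinyloxy) derivative of 12 | CC(C)[Si](OCOc1cc(OCOC)c2c(c1OC(Br)=C)C[C@]1(CCC[C@@H](C)O1)OC2=O)(C(C)C)C(C)C
F7 | step 9 | 5-(ethynyloxy) derivative of 12 | CC(C)[Si](OCOc1cc(OCOC)c2c(c1OC#C)C[C@]1(CCC[C@@H](C)O1)OC2=O)(C(C)C)C(C)C
F8 | step 10 | 4-(2-pentyl-1,3-dioxolan-2-yl)but-2-ynoic anhydride | CCCCCC1(OCCO1)CC#CC(=O)OC(=O)C#CCC1(CCCCC)OCCO1
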